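## Analysis of the target

Target 31 is a monocyclic, chlorinated bisabolane-type diester. Numbering used throughout: ring A carbons C1–C6 (C1 bears the side chain, C2 is CH2, C3 bears Cl, C4 bears CH3 and OH, C5 the angelate, C6 a free OH); chain C7 (with methylene carbon C14), C8 (angelate), C9, and the C10–C11 epoxide.

Ring A carries five contiguous stereocentres (1R, 3S, 4S, 5S, 6S). The side chain at C1 and the oxygens at C4, C5 and C6 all lie on one face, with chlorine and the C4 methyl on the other. In the chair with the side chain equatorial, C3–Cl and C4–OH are therefore trans-diaxial, and the C4 and C6 hydroxyls are 1,3-diaxial. Two further stereocentres, C8 (S) and C10 (R), sit in the chain and are remote from the ring.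

The sensitive groups are the two angelates (Z to E isomerisation, acyl migration to neighbouring hydroxyls), the chlorohydrin (closes to an epoxide with base), the acid-labile trisubstituted epoxide and the allylic ester. The difficulty lies in telling five oxygen functions apart, in the contra-steric cis relation of C1 and C6, and in an endgame that may be neither strongly acidic nor strongly basic.

The strategy rests on C7. It is a 1,1-disubstituted alkene carbon bonded to ring C1, to C14 and to the oxygenated C8, which is what results when an acyl carbon is attached to the internal carbon of a C1 vinyl group. A cyclopropanol assembled from that vinyl group and an ester delivers this after ring opening.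

## Retrosynthetic reasoning

**Epoxide (31 to 30).** The C10–O bond of the epoxide is cut first, giving hydroxy mesylate 30. The epoxide is the most acid-sensitive group and is therefore formed last. The forward closure must invert C10 (10S to 10R) and must outrun closure of the ring chlorohydrin.

**Protecting-group moves (30 to 27).** Behind 30 lie the C6 aryl ether 29, the C10/C11 diol 28 and the acetonide 27. The order is fixed by selectivity: the acetonide comes off and the mesylate goes on while C6 is still blocked, so only one secondary hydroxyl is free. The aryl ether is then removed oxidatively under acid, before any epoxide exists.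

**Ring functionality (27 to 24).** Cutting the C5 ester gives diol 26. The C3–Cl bond is disconnected to epoxy alcohol 25, because anti opening at the secondary carbon gives exactly the trans-diaxial chlorohydrin. The epoxide is traced to allylic alcohol 24, whose C5 hydroxyl directs oxygen to its own face. Chlorine thus enters late and is never carried through organometallic steps.

**C5 and C8 oxygens (24 to 22).** The C5 hydroxyl of 24 comes from silyl ether 23, and the C8 ester of 23 from allylic alcohol 22. The C8 ester has to be in place before the directed epoxidation, so that the C7=C14 alkene has no free allylic hydroxyl.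

**C8 stereocentre (22 to 21).** The C8–H bond is cut to enone 21. C8 is remote from the ring centres, so a reagent-controlled reduction is planned.

**Key disconnection (21 to 12 and 18).** In 21 the carbonyl carbon C8 is bonded to C7, which also carries C14 and C1. Cutting C7–C8 directly would need an acyl anion to add to the internal carbon of an alkene. The workable equivalent is cyclopropanol 20, in which C8 is bonded to both C7 and C14. Cutting both bonds gives vinyl compound 12 and ester 18. This divides the target into a ring piece with three ring stereocentres and a chain piece with C10, and it places the ketone at C8 ready for reduction. The forward reaction must select the monosubstituted alkene and, on opening, must cleave C8–C14 and not C8–C7.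

**Ring piece (12 to 7).** The silyl ether 12 comes from alcohol 11, and the C5–H bond is cut to ketone 10. The C6–O bond of 10 is made with inversion from the trans ketol 9, because oxidation of an enolate next to C1 can only give the trans isomer. Ketol 9 comes from enone 7 by α′-hydroxylation.

**Enone (7 to 1 and 4).** The C3=C4 unsaturation of 7 is traced through silyl enol ether 6 to ketone 5. The C1–vinyl bond of 5 is cut by conjugate addition to 3 and 4. The methyl group is placed first, on 1, so that no regiochemical choice arises later.

**Chain piece (18 to 13).** Ester 18 is traced through lactone 16 and dioxolanone 14 to 13. The two carboxyl groups of 13 are told apart by acetal formation, the two C11 methyl groups are added to the activated carboxyl, and C10 comes unchanged from the chiral pool.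

## Alternatives that were turned down

**Alternative 1:** chlorolactone template.
- Disconnection and key step: C3–Cl and C4–O are made together by chlorolactonisation of the diene acid A2. The C1 carboxyl bridges to C4 while electrophilic chlorine enters C3 from the other face, giving the bridged lactone A1.
- For it: regiochemistry and the trans relation of Cl and O are certain, because only attack at C4 can close the bridge. The chlorine on the two-carbon bridge should also shield one face of the remaining C5=C6 alkene, steering oxygenation to the wanted face. On these two points it is stronger than the chosen route, which needs a directed epoxidation and a regioselective opening (steps 17 and 18).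
- Against it: C7 is locked in as a lactone carbonyl. Opening it with a carbon nucleophile frees the C4 alkoxide anti to C3–Cl, which would close to an epoxide at once. C7 would then still need methylenation next to the epimerisable C1. Chlorine is carried from the start through every later step, and A2 needs its own asymmetric synthesis and is prone to aromatisation.
- Comparison: the chosen strategy offers instead a C7 that arrives at the right oxidation level together with C8–C11, and a chlorine that enters at step 18.

**Alternative 2:** Diels–Alder union.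
- Disconnection and key step: C1–C6 and C2–C3 are formed by an endo Diels–Alder reaction of silyloxydiene A4 with the chiral α′-alkoxy vinyl ketone A5 (derivable from 13), under activation by a chelating magnesium Lewis acid, giving A3.
- For it: it is the most convergent plan. Ring and chain are joined in one step, with C1 and C6 set cis by the endo rule and the face set by the chelated C8 centre. In step count to the full skeleton it beats the chosen route clearly.
- Against it: A3 has its ring alkene at C4=C5 and no oxygen at C5, so an epoxidation and allylic transposition are needed before the chlorohydrin can be built. C7 is a ketone flanked by the epimerisable C1 and a β-silyloxy group, so methylenation risks epimerisation and β-elimination. The chain alkene still needs a late asymmetric epoxidation beside other alkenes.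
- Comparison: the chosen strategy offers instead a ring whose C3=C4 alkene and C5/C6 oxygens are in place before coupling, and a C7 formed directly as the alkene carbon.

**Alternative 3:** arene dihydrodiol with tethered radical cyclisation.
- Disconnection and key step: C1–C7 is formed by 5-exo cyclisation of the radical from bromoacetal A7, itself made from the arene cis-dihydrodiol A8, giving the cis-fused acetal A6.
- For it: C5, C6, the C4 methyl and the C3=C4 alkene come enantiopure from A8, and the tether forces C1–C7 cis to C6–O. This solves in one step what the chosen route spends steps 5 to 7 on, and for the ring stereotriad it is the stronger plan.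
- Against it: the allyl radical formed after cyclisation can be reduced at C2 or C4, so alkene regiochemistry is at risk. The two hydroxyls of A8 must first be differentiated. In A6, C7 is a CH2 and C8 an acetal carbon, so C14, C9–C11 and the C8 and C10 centres must all still be added, and the C6 oxygen must be released and protected again.
- Comparison: the chosen strategy offers instead the whole C7/C14/C8–C11 unit, with C10 preset, in one coupling and one oxidation.

Key step: step 12

Assumption: the (S)-BINAP–rhodium catalyst is taken to add the vinyl group to 3 with the facial sense known for aryl and alkenyl additions to cyclohex-2-en-1-one (5S product); should the sense be opposite, (R)-BINAP is used and nothing else changes.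

## Route

Step 1
Reactants: 1 cyclohex-2-en-1-one
Product: 3 (±)-6-methylcyclohex-2-en-1-one, via lithium dienolate 2 (not isolated)
Conditions: LiN(iPr)2, THF, −78 °C; MeI, −78 → 0 °C
Reagents that add atoms: iodomethane, CI
Why: Kinetic α′-deprotonation gives the cross-conjugated dienolate, which is C-methylated (enolate alkylation); placing the methyl group now removes any later regiochemical question.

Step 2
Reactants: 3 (±)-6-methylcyclohex-2-en-1-one; 4 potassium vinyltrifluoroborate
Product: 5 (5S)-5-ethenyl-2-methylcyclohexan-1-one (both C2 epimers)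
Conditions: Rh(acac)(C2H4)2 (3 mol %), (S)-BINAP, dioxane/H2O (10:1), 100 °C
Reagents that add atoms: none
Why: Hayashi–Miyaura rhodium-catalysed asymmetric 1,4-addition; the catalyst should control the face of the enone irrespective of the remote methyl centre and set C1 of the target (5S here). The C2 methyl centre is left as a mixture because steps 3 and 4 erase it.

Step 3
Reactants: 5 (5S)-5-ethenyl-2-methylcyclohexan-1-one
Product: 6 trimethyl{[(5S)-5-ethenyl-2-methylcyclohex-1-en-1-yl]oxy}silane
Conditions: Me3SiCl, NaI, Et3N, MeCN, rt
Reagents that add atoms: chlorotrimethylsilane, C[Si](C)(C)Cl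
Why: Thermodynamic enol silylation with iodotrimethylsilane made in situ should converge both C2 epimers on the more substituted, tetrasubstituted silyl enol ether.

Step 4
Reactants: 6 trimethyl{[(5S)-5-ethenyl-2-methylcyclohex-1-en-1-yl]oxy}silane
Product: 7 (5S)-5-ethenyl-2-methylcyclohex-2-en-1-one
Conditions: Pd(OAc)2 (10 mol %), O2 (1 atm), dry DMSO, rt
Reagents that add atoms: none
Why: Saegusa–Ito oxidation: the palladium enolate undergoes β-hydride elimination toward C3 to give the 2-methyl enone, and O2 reoxidises zerovalent palladium. The isolated vinyl group should survive under anhydrous conditions.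

Step 5
Reactants: 7 (5S)-5-ethenyl-2-methylcyclohex-2-en-1-one
Product: 9 (5R,6R)-5-ethenyl-6-hydroxy-2-methylcyclohex-2-en-1-one, via potassium dienolate 8 (not isolated)
Conditions: KN(SiMe3)2, THF, −78 °C; 2-(benzenesulfonyl)-3-phenyloxaziridine; aq. NH4Cl
Reagents that add atoms: 2-(benzenesulfonyl)-3-phenyloxaziridine, O=S(=O)(c1ccccc1)N1OC1c1ccccc1
Why: The only enolisable α′ position (C6 of the target) gives the cross-conjugated dienolate; Davis enolate hydroxylation occurs anti to the neighbouring vinyl group, so the hydroxyl should be trans to it.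

Step 6
Reactants: 9 (5R,6R)-5-ethenyl-6-hydroxy-2-methylcyclohex-2-en-1-one
Product: 10 (5R,6S)-5-ethenyl-6-(4-methoxyphenoxy)-2-methylcyclohex-2-en-1-one
Conditions: 4-methoxyphenol, PPh3, diisopropyl azodicarboxylate, toluene, 0 °C → rt
Reagents that add atoms: 4-methoxyphenol, COc1ccc(O)cc1
Why: Mitsunobu etherification: the oxyphosphonium of the α-ketol is displaced by phenoxide with inversion, so the trans ketol becomes the cis aryl ether and the C6 protecting group is installed in the same operation. No anti-periplanar β-hydrogen is available for elimination.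

Step 7
Reactants: 10 (5R,6S)-5-ethenyl-6-(4-methoxyphenoxy)-2-methylcyclohex-2-en-1-one
Product: 11 (1R,5R,6S)-5-ethenyl-6-(4-methoxyphenoxy)-2-methylcyclohex-2-en-1-ol
Conditions: NaBH4, CeCl3·7H2O, MeOH, −78 °C
Reagents that add atoms: none
Why: Luche 1,2-reduction: with the vinyl group equatorial the aryloxy group is axial, and hydride should add axially from the face opposite to it, placing the new hydroxyl cis to both neighbours (C5 of the target).

Step 8
Reactants: 11 (1R,5R,6S)-5-ethenyl-6-(4-methoxyphenoxy)-2-methylcyclohex-2-en-1-ol
Product: 12 tert-butyl{[(1R,5R,6S)-5-ethenyl-6-(4-methoxyphenoxy)-2-methylcyclohex-2-en-1-yl]oxy}dimethylsilane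
Conditions: tBuMe2SiOTf, 2,6-lutidine, CH2Cl2, −78 → 0 °C
Reagents that add atoms: tert-butyldimethylsilyl trifluoromethanesulfonate, CC(C)(C)[Si](C)(C)OS(=O)(=O)C(F)(F)F
Why: Silylation of the hindered allylic alcohol with the silyl triflate; the silyl ether protects C5 through the titanium, palladium and borane steps and can later be removed beside the aryl ether.

Step 9
Reactants: 13 L-malic acid
Product: 14 2-[(4S)-2,2-dimethyl-5-oxo-1,3-dioxolan-4-yl]acetic acid
Conditions: Me2C(OMe)2, TsOH·H2O (cat.), rt
Reagents that add atoms: 2,2-dimethoxypropane, COC(C)(C)OC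
Why: Acid-catalysed acetalisation takes the α-hydroxy acid unit into the five-membered dioxolanone and leaves the β-carboxyl free, which differentiates the two carboxyl groups.

Step 10
Reactants: 14 2-[(4S)-2,2-dimethyl-5-oxo-1,3-dioxolan-4-yl]acetic acid
Product: 16 (4S)-4-hydroxy-5,5-dimethyloxolan-2-one, via dihydroxy acid 15 (not isolated)
Conditions: MeMgBr (4.5 equiv), THF, 0 °C → rt; then 2 M HCl
Reagents that add atoms: methylmagnesium bromide, C[Mg]Br
Why: The first equivalent forms the unreactive magnesium carboxylate; double Grignard addition to the activated dioxolanone carbonyl releases acetone and gives the tertiary carbinol, and acidification closes the γ-lactone. The stereocentre is not touched.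

Step 11
Reactants: 16 (4S)-4-hydroxy-5,5-dimethyloxolan-2-one
Product: 18 methyl 2-[(4S)-2,2,5,5-tetramethyl-1,3-dioxolan-4-yl]acetate, via dihydroxy ester 17 (not isolated)
Conditions: Me2C(OMe)2, MeOH, TsOH·H2O (cat.), rt
Reagents that add atoms: 2,2-dimethoxypropane, COC(C)(C)OC; methanol, CO
Why: Acid-catalysed methanolysis opens the lactone and the diol is trapped as its acetonide (transacetalisation), the usual way from β-hydroxy γ-lactones to acetonide esters; excess 2,2-dimethoxypropane should drive the equilibrium.

Step 12
Reactants: 12 tert-butyl{[(1R,5R,6S)-5-ethenyl-6-(4-methoxyphenoxy)-2-methylcyclohex-2-en-1-yl]oxy}dimethylsilane; 18 methyl 2-[(4S)-2,2,5,5-tetramethyl-1,3-dioxolan-4-yl]acetate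
Product: 20 cyclopropanol with C8 bonded to C7 and C14 (ring and dioxolane configured as in 12 and 18; both cyclopropane carbons undefined), via titanacyclopropane 19 (not isolated)
Conditions: Ti(OiPr)4 (1.2 equiv), c-C6H11MgCl (4.5 equiv, slow addition), 18 (2 equiv), THF, rt
Reagents that add atoms: none
Why: Ti(OiPr)4 and two equivalents of c-C6H11MgCl give a dicyclohexyltitanium that loses cyclohexane to form a cyclohexene complex of divalent titanium, a titanacyclopropane, and the monosubstituted vinyl group of 12 displaces the cyclohexene to give 19. The ester carbonyl of 18 inserts into the less hindered Ti–C14 bond (forming C8–C14), methoxide leaves the oxatitanacyclopentane, and the resulting β-titanio ketone adds through its Ti–C7 bond to its own carbonyl (forming C7–C8), a 3-exo-trig closure that gives the cyclopropanolate. The closest known reaction type is the Kulinkovich hydroxycyclopropanation in its alkene ligand-exchange form, established for terminal alkenes and esters. The two cyclopropane centres (C7, C8) should form mainly with the carbon substituents cis, as the least hindered oxatitanacycle dictates, but they are not controlled on purpose because step 13 erases both; no lasting stereocentre is made, and C1 and C10 are not enolisable and stay untouched. The step needs chemoselectivity for the vinyl group: a trisubstituted ring alkene cannot displace cyclohexene from titanium, and the silyl ether, aryl ether and acetonide oxygens are not β to either titanium-bound carbon, so no β-alkoxide elimination is open. It also needs the Grignard reagent to react with titanium and not with the ester, which slow addition and the low nucleophilicity of a secondary Grignard reagent should secure; the simpler partner 18 is used in excess.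

Step 13
Reactants: 20 cyclopropanol
Product: 21 3-[(1R,5R,6S)-5-(tert-butyldimethylsilyloxy)-6-(4-methoxyphenoxy)-4-methylcyclohex-3-en-1-yl]-1-[(4S)-2,2,5,5-tetramethyl-1,3-dioxolan-4-yl]but-3-en-2-one
Conditions: Pd(OAc)2 (10 mol %), pyridine, O2 (1 atm), toluene, 80 °C
Reagents that add atoms: none
Why: Palladium-mediated cyclopropanol ring opening: the palladium alkoxide cleaves the less substituted C8–C14 bond by β-carbon elimination, and β-hydride elimination from C7 of the palladium homoenolate gives the α-methylene ketone while O2 reoxidises zerovalent palladium. Both cyclopropane stereocentres disappear and no free secondary alcohol is present to be oxidised.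

Step 14
Reactants: 21 α-methylene ketone
Product: 22 (2S)-3-[(1R,5R,6S)-5-(tert-butyldimethylsilyloxy)-6-(4-methoxyphenoxy)-4-methylcyclohex-3-en-1-yl]-1-[(4S)-2,2,5,5-tetramethyl-1,3-dioxolan-4-yl]but-3-en-2-ol (8S alcohol)
Conditions: (R)-2-methyl-CBS-oxazaborolidine (20 mol %), catecholborane, toluene, −78 °C
Reagents that add atoms: none
Why: Corey–Bakshi–Shibata reduction with the 1,1-disubstituted alkenyl group as the large substituent; the (R)-oxazaborolidine should give the 8S alcohol (the sense opposite to the (S)-catalyst/aryl ketone case), and catecholborane at low temperature avoids hydroboration and conjugate reduction.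

Step 15
Reactants: 22 8S allylic alcohol
Product: 23 C8 angelate of 22 (C5 silyl ether and C6 aryl ether and acetonide retained; 1R,5R,6S,8S,10S)
Conditions: angelic acid, 2,4,6-trichlorobenzoyl chloride, Et3N, toluene, rt; then 22, 75 °C
Reagents that add atoms: angelic acid, C/C=C(/C)C(O)=O
Why: Yamaguchi-type esterification through the mixed 2,4,6-trichlorobenzoic anhydride without a nucleophilic pyridine catalyst, conditions known to preserve the Z geometry of angelates.

Step 16
Reactants: 23 C8 angelate
Product: 24 C5 allylic alcohol (C8 angelate and C6 aryl ether and acetonide retained; 1R,5R,6S,8S,10S)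
Conditions: HF·pyridine, pyridine, THF, 0 °C → rt
Reagents that add atoms: none
Why: Fluoride-mediated desilylation under buffered conditions cleaves the allylic silyl ether, while the acetonide, the aryl ether and the ester are stable.

Step 17
Reactants: 24 C5 allylic alcohol
Product: 25 C3–C4 epoxide with oxygen cis to the C5 hydroxyl (1R,3R,4S,5S,6S,8S,10S)
Conditions: VO(acac)2 (5 mol %), tBuOOH, CH2Cl2, 0 °C → rt
Reagents that add atoms: tert-butyl hydroperoxide, CC(C)(C)OO
Why: Vanadium-catalysed hydroxyl-directed epoxidation: the C5 alkoxide on vanadium delivers oxygen to its own face of the C3=C4 bond, and the C7=C14 and angelate alkenes, which have no free allylic hydroxyl, should be left alone.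

Step 18
Reactants: 25 epoxy alcohol
Product: 26 chlorohydrin diol with 3S chloride and free C4 and C5 hydroxyls (1R,3S,4S,5S,6S,8S,10S)
Conditions: Ti(OiPr)4 (1.5 equiv), Et2NH·HCl, CH2Cl2, rt
Reagents that add atoms: diethylammonium chloride, CC[NH2+]CC.[Cl-]
Why: Titanium-assisted opening of a 2,3-epoxy alcohol: chelation of the C5 alkoxide and the epoxide oxygen directs chloride to the distal, secondary C3 with inversion, which is also the trans-diaxial mode. This gives the 3S chloride and the 4S tertiary alcohol.

Step 19
Reactants: 26 chlorohydrin diol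
Product: 27 C5,C8-bis-angelate (C4 hydroxyl free; C6 aryl ether and acetonide retained)
Conditions: angelic acid, 2,4,6-trichlorobenzoyl chloride, Et3N, toluene, rt; then 26, 75 °C
Reagents that add atoms: angelic acid, C/C=C(/C)C(O)=O
Why: The same mixed-anhydride acylation as in step 15; only the secondary C5 hydroxyl should react, the tertiary C4 hydroxyl being inert, and a tertiary amine in toluene is too weak a base to close the chlorohydrin readily.

Step 20
Reactants: 27 bis-angelate acetonide
Product: 28 C10,C11-diol (10S)
Conditions: AcOH/H2O (4:1), 50 °C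
Reagents that add atoms: none
Why: Acid-catalysed acetal hydrolysis; the esters, the chlorohydrin and the aryl ether are stable to aqueous acetic acid, and stronger acid is avoided to prevent pinacol-type rearrangement of the diol.

Step 21
Reactants: 28 diol
Product: 29 C10 methanesulfonate (10S; C11 hydroxyl free)
Conditions: MeSO2Cl, pyridine, CH2Cl2, 0 °C
Reagents that add atoms: methanesulfonyl chloride, CS(=O)(=O)Cl
Why: Selective sulfonylation of the only free secondary hydroxyl; the tertiary hydroxyls at C4 and C11 do not react under these conditions, and C6 is still protected.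

Step 22
Reactants: 29 mesylate
Product: 30 C6 alcohol (hydroxy mesylate; 1R,3S,4S,5S,6S,8S,10S)
Conditions: (NH4)2Ce(NO3)6 (2.5 equiv), MeCN/H2O (4:1), 0 °C
Reagents that add atoms: none
Why: Oxidative cleavage of the 4-methoxyphenyl ether by tetravalent cerium (one-electron oxidation of the arene, then hydrolysis to the quinone) under acidic conditions that leave mesylate, chlorohydrin and esters intact. It is placed before epoxide formation because the epoxide would not survive the acid.

Step 23
Reactants: 30 hydroxy mesylate
Product: 31 target CNP0158207.1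
Conditions: K2CO3, MeOH, 0 °C, short reaction time
Reagents that add atoms: none
Why: Intramolecular Williamson reaction: the C11 alkoxide displaces the C10 sulfonate with inversion (3-exo-tet), turning 10S into the 10R epoxide. A sulfonate leaves much faster than the ring chloride, so brief exposure to mild base in the cold should spare the chlorohydrin and the angelates.

## Compound list

1 | cyclohex-2-en-1-one | O=C1C=CCCC1 | starting material
2 | lithium cyclohexa-1,5-dien-1-olate | [Li+].[O-]C1=CCCC=C1 | intermediate
3 | (±)-6-methylcyclohex-2-en-1-one | CC1CCC=CC1=O | intermediate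
4 | potassium vinyltrifluoroborate | [K+].F[B-](F)(F)C=C | starting material
5 | (5S)-5-ethenyl-2-methylcyclohexan-1-one (both C2 epimers) | C=C[C@H]1CCC(C)C(=O)C1 | intermediate
6 | trimethyl{[(5S)-5-ethenyl-2-methylcyclohex-1-en-1-yl]oxy}silane | C=C[C@H]1CCC(C)=C(O[Si](C)(C)C)C1 | intermediate
7 | (5S)-5-ethenyl-2-methylcyclohex-2-en-1-one | C=C[C@H]1CC=C(C)C(=O)C1 | intermediate
8 | potassium dienolate of 7 (deprotonated at C6) | [K+].C=C[C@H]1CC=C(C)C([O-])=C1 | intermediate
9 | (5R,6R)-5-ethenyl-6-hydroxy-2-methylcyclohex-2-en-1-one (hydroxyl trans to vinyl) | C=C[C@H]1CC=C(C)C(=O)[C@@H]1O | intermediate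
10 | (5R,6S)-5-ethenyl-6-(4-methoxyphenoxy)-2-methylcyclohex-2-en-1-one (aryloxy cis to vinyl) | C=C[C@H]1CC=C(C)C(=O)[C@H]1Oc2ccc(OC)cc2 | intermediate
11 | (1R,5R,6S)-5-ethenyl-6-(4-methoxyphenoxy)-2-methylcyclohex-2-en-1-ol (all-cis) | C=C[C@H]1CC=C(C)[C@@H](O)[C@H]1Oc2ccc(OC)cc2 | intermediate
12 | tert-butyl{[(1R,5R,6S)-5-ethenyl-6-(4-methoxyphenoxy)-2-methylcyclohex-2-en-1-yl]oxy}dimethylsilane | C=C[C@H]1CC=C(C)[C@@H](O[Si](C)(C)C(C)(C)C)[C@H]1Oc2ccc(OC)cc2 | intermediate
13 | L-malic acid, (2S)-2-hydroxybutanedioic acid | OC(=O)C[C@H](O)C(O)=O | starting material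
14 | 2-[(4S)-2,2-dimethyl-5-oxo-1,3-dioxolan-4-yl]acetic acid | OC(=O)C[C@@H]1OC(C)(C)OC1=O | intermediate
15 | (3S)-3,4-dihydroxy-4-methylpentanoic acid | OC(=O)C[C@H](O)C(C)(C)O | intermediate
16 | (4S)-4-hydroxy-5,5-dimethyloxolan-2-one | O=C1C[C@H](O)C(C)(C)O1 | intermediate
17 | methyl (3S)-3,4-dihydroxy-4-methylpentanoate | COC(=O)C[C@H](O)C(C)(C)O | intermediate
18 | methyl 2-[(4S)-2,2,5,5-tetramethyl-1,3-dioxolan-4-yl]acetate | COC(=O)C[C@@H]1OC(C)(C)OC1(C)C | intermediate
19 | diisopropoxytitanacyclopropane of 12 (titanium bridging C7 and C14) | CC(C)O[Ti]1(OC(C)C)CC1[C@H]2CC=C(C)[C@@H](O[Si](C)(C)C(C)(C)C)[C@H]2Oc3ccc(OC)cc3 | intermediate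
20 | 2-[(1R,5R,6S)-5-(tert-butyldimethylsilyloxy)-6-(4-methoxyphenoxy)-4-methylcyclohex-3-en-1-yl]-1-{[(4S)-2,2,5,5-tetramethyl-1,3-dioxolan-4-yl]methyl}cyclopropan-1-ol (cyclopropane carbons undefined) | OC1(C[C@@H]2OC(C)(C)OC2(C)C)CC1[C@H]3CC=C(C)[C@@H](O[Si](C)(C)C(C)(C)C)[C@H]3Oc4ccc(OC)cc4 | intermediate
21 | 3-[(1R,5R,6S)-5-(tert-butyldimethylsilyloxy)-6-(4-methoxyphenoxy)-4-methylcyclohex-3-en-1-yl]-1-[(4S)-2,2,5,5-tetramethyl-1,3-dioxolan-4-yl]but-3-en-2-one | C=C(C(=O)C[C@@H]1OC(C)(C)OC1(C)C)[C@H]2CC=C(C)[C@@H](O[Si](C)(C)C(C)(C)C)[C@H]2Oc3ccc(OC)cc3 | intermediate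
22 | (2S)-3-[(1R,5R,6S)-5-(tert-butyldimethylsilyloxy)-6-(4-methoxyphenoxy)-4-methylcyclohex-3-en-1-yl]-1-[(4S)-2,2,5,5-tetramethyl-1,3-dioxolan-4-yl]but-3-en-2-ol (8S alcohol) | C=C([C@H](C[C@@H]1OC(C)(C)OC1(C)C)O)[C@H]2CC=C(C)[C@@H](O[Si](C)(C)C(C)(C)C)[C@H]2Oc3ccc(OC)cc3 | intermediate
23 | (2Z)-2-methylbut-2-enoate (angelate) of 22 at C8 | C=C([C@H](C[C@@H]1OC(C)(C)OC1(C)C)OC(=O)/C(C)=C\C)[C@H]2CC=C(C)[C@@H](O[Si](C)(C)C(C)(C)C)[C@H]2Oc3ccc(OC)cc3 | intermediate
24 | C5 allylic alcohol: 23 without the silyl group (1R,5R,6S,8S,10S) | C=C([C@H](C[C@@H]1OC(C)(C)OC1(C)C)OC(=O)/C(C)=C\C)[C@H]2CC=C(C)[C@@H](O)[C@H]2Oc3ccc(OC)cc3 | intermediate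
25 | C3–C4 epoxide of 24, oxygen cis to the C5 hydroxyl (1R,3R,4S,5S,6S,8S,10S) | C=C([C@H](C[C@@H]1OC(C)(C)OC1(C)C)OC(=O)/C(C)=C\C)[C@H]2C[C@H]3O[C@@]3(C)[C@@H](O)[C@H]2Oc4ccc(OC)cc4 | intermediate
26 | chlorohydrin diol: 3S chloride, 4S tertiary alcohol, free C5 hydroxyl, C8 angelate, C6 aryl ether, C10/C11 acetonide | C=C([C@H](C[C@@H]1OC(C)(C)OC1(C)C)OC(=O)/C(C)=C\C)[C@H]2C[C@H](Cl)[C@@](C)(O)[C@@H](O)[C@H]2Oc3ccc(OC)cc3 | intermediate
27 | C5,C8-bis-angelate of 26 | C=C([C@H](C[C@@H]1OC(C)(C)OC1(C)C)OC(=O)/C(C)=C\C)[C@H]2C[C@H](Cl)[C@@](C)(O)[C@@H](OC(=O)/C(C)=C\C)[C@H]2Oc3ccc(OC)cc3 | intermediate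
28 | C10,C11-diol (10S) from 27 | C=C([C@H](C[C@H](O)C(C)(C)O)OC(=O)/C(C)=C\C)[C@H]1C[C@H](Cl)[C@@](C)(O)[C@@H](OC(=O)/C(C)=C\C)[C@H]1Oc2ccc(OC)cc2 | intermediate
29 | C10 methanesulfonate (10S) of 28 | C=C([C@H](C[C@H](OS(C)(=O)=O)C(C)(C)O)OC(=O)/C(C)=C\C)[C@H]1C[C@H](Cl)[C@@](C)(O)[C@@H](OC(=O)/C(C)=C\C)[C@H]1Oc2ccc(OC)cc2 | intermediate
30 | hydroxy mesylate with free C6 hydroxyl (1R,3S,4S,5S,6S,8S,10S) | C=C([C@H](C[C@H](OS(C)(=O)=O)C(C)(C)O)OC(=O)/C(C)=C\C)[C@H]1C[C@H](Cl)[C@@](C)(O)[C@@H](OC(=O)/C(C)=C\C)[C@H]1O | intermediate
31 | CNP0158207.1 (1R,3S,4S,5S,6S,8S,10R) | C=C([C@H](C[C@H]1OC1(C)C)OC(=O)/C(C)=C\C)[C@H]1C[C@H](Cl)[C@@](C)(O)[C@@H](OC(=O)/C(C)=C\C)[C@H]1O | target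

## Step count and least certain steps

Total step count: 23. Longest linear sequence: 20 steps (steps 1–8, then 12–23); the chain branch (steps 9–11) joins at step 12.

**Step 12 (key step).** Most likely failure: ligand exchange at the α-branched vinyl group of 12 is too slow, so the cyclohexene–titanium species or the Grignard reagent attacks or reduces the ester carbonyl of 18, or the ester is lost through enolisation. Fallback, setting out from 12 and 18 and returning at 21: Tsuji–Wacker oxidation of 12 (PdCl2, CuCl, O2, DMF/H2O) gives the methyl ketone F1. Kinetic enolisation on the methyl side (KN(SiMe3)2, −78 °C) and trapping with N-phenylbis(trifluoromethanesulfonimide) gives the vinyl triflate F2. Ester 18 is reduced with iBu2AlH at −78 °C to the aldehyde F3. A Nozaki–Hiyama–Kishi coupling of F2 with F3 (CrCl2, NiCl2 cat., DMF) forms C7–C8 as the allylic alcohol F4 (both C8 epimers), and Dess–Martin oxidation gives 21.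

**Step 6.** Most likely failure: slow displacement at the hindered α-keto carbon by a weakly acidic phenol, with alkylation of the reduced azodicarboxylate or epimerisation of the cis aryloxy ketone back to trans. Fallback, from 9 and returning at 12, sets C6 by hydride instead of by substitution. Ketol 9 is silylated (Et3SiCl, imidazole) to the trans triethylsilyl ether F5. Luche reduction gives the allylic alcohol F6 (hydroxyl cis to vinyl), and silylation of C5 gives the bis-silyl ether F7. The triethylsilyl group is removed selectively (pyridinium p-toluenesulfonate, MeOH) to the trans alcohol F8, and Dess–Martin oxidation gives the C6 ketone F9. LiBH(s-Bu)3 at −78 °C, attacking anti to both flanking substituents, gives the all-cis alcohol F10. Copper-catalysed O-arylation with 4-iodoanisole (CuI, 3,4,7,8-tetramethyl-1,10-phenanthroline, Cs2CO3, toluene, 110 °C), which does not touch the carbinol centre, then gives 12.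

**Step 14.** Most likely failure: poor facial selectivity, because the two ketone substituents differ less in size than in aryl alkyl ketones and the ring stereocentre next to C7 may oppose the catalyst. Fallback, from 21 and returning at 22: hydrolysis of the acetonide (AcOH/H2O) gives the β-hydroxy enone F11. Evans–Saksena reduction (Me4NBH(OAc)3, MeCN/AcOH, −30 °C), in which the C10 hydroxyl delivers hydride internally, gives the 1,3-anti triol F12; the 8S,10S relation is the anti one. Re-forming the five-membered acetonide on the C10/C11 diol (Me2C(OMe)2, pyridinium p-toluenesulfonate) gives 22.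

**Step 19.** Most likely failure: slow acylation of the hindered C5 hydroxyl, leaving time for Z to E isomerisation of the angeloyl group or for amine-induced closure of the chlorohydrin. Fallback, from 25 and returning at 27, reverses the order. Epoxy alcohol 25 is acylated by the same mixed-anhydride method to the epoxy diester F13, where no chlorohydrin is present. The epoxide is then opened with LiCl and AcOH in THF. Without the chelating hydroxyl, regioselectivity rests on trans-diaxial opening at the secondary C3 and on the electron-withdrawing C5 ester, which disfavours attack at C4.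

**Step 23.** Most likely failure: competing closure of the ring chlorohydrin (C4 alkoxide anti-periplanar to C3–Cl) and base-induced migration of the C5 angeloyl group to the free C6 hydroxyl. Fallback, from 30 and returning at 31: the cis-1,3-diaxial C4/C6 diol is tied up as the cyclic phenylboronate F14 (PhB(OH)2, toluene, molecular sieves). The epoxide is closed with 1,8-diazabicyclo[5.4.0]undec-7-ene in CH2Cl2 to the boronate epoxide F15, and exchange with pinacol under neutral conditions releases 31.

## Further compounds

F1 | step 12 | methyl ketone: 1-[5-(tert-butyldimethylsilyloxy)-6-(4-methoxyphenoxy)-4-methylcyclohex-3-en-1-yl]ethan-1-one, ring configured as in 12 | CC(=O)[C@H]1CC=C(C)[C@@H](O[Si](C)(C)C(C)(C)C)[C@H]1Oc2ccc(OC)cc2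
F2 | step 12 | vinyl triflate: 1-[5-(tert-butyldimethylsilyloxy)-6-(4-methoxyphenoxy)-4-methylcyclohex-3-en-1-yl]ethenyl trifluoromethanesulfonate, ring configured as in 12 | C=C(OS(=O)(=O)C(F)(F)F)[C@H]1CC=C(C)[C@@H](O[Si](C)(C)C(C)(C)C)[C@H]1Oc2ccc(OC)cc2
F3 | step 12 | 2-[(4S)-2,2,5,5-tetramethyl-1,3-dioxolan-4-yl]acetaldehyde | O=CC[C@@H]1OC(C)(C)OC1(C)C
F4 | step 12 | allylic alcohol 22 as a mixture of both C8 epimers | C=C(C(O)C[C@@H]1OC(C)(C)OC1(C)C)[C@H]2CC=C(C)[C@@H](O[Si](C)(C)C(C)(C)C)[C@H]2Oc3ccc(OC)cc3
F5 | step 6 | triethylsilyl ether of 9 (silyloxy trans to vinyl) | C=C[C@H]1CC=C(C)C(=O)[C@@H]1O[Si](CC)(CC)CC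
F6 | step 6 | allylic alcohol from F5 (C5 hydroxyl cis to vinyl, C6 triethylsilyloxy trans) | C=C[C@H]1CC=C(C)[C@@H](O)[C@@H]1O[Si](CC)(CC)CC
F7 | step 6 | C5 tert-butyldimethylsilyl, C6 triethylsilyl bis-ether | C=C[C@H]1CC=C(C)[C@@H](O[Si](C)(C)C(C)(C)C)[C@@H]1O[Si](CC)(CC)CC
F8 | step 6 | C6 alcohol trans to vinyl, C5 tert-butyldimethylsilyl ether | C=C[C@H]1CC=C(C)[C@@H](O[Si](C)(C)C(C)(C)C)[C@@H]1O
F9 | step 6 | C6 ketone: 2-(tert-butyldimethylsilyloxy)-6-ethenyl-3-methylcyclohex-3-en-1-one, C1 and C5 as in 12 | C=C[C@H]1CC=C(C)[C@@H](O[Si](C)(C)C(C)(C)C)C1=O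
F10 | step 6 | all-cis C6 alcohol: 12 with hydroxyl in place of the aryloxy group | C=C[C@H]1CC=C(C)[C@@H](O[Si](C)(C)C(C)(C)C)[C@H]1O
F11 | step 14 | β-hydroxy enone: 21 with free C10 and C11 hydroxyls | C=C(C(=O)C[C@H](O)C(C)(C)O)[C@H]1CC=C(C)[C@@H](O[Si](C)(C)C(C)(C)C)[C@H]1Oc2ccc(OC)cc2
F12 | step 14 | 8S,10S (1,3-anti) triol: 22 with free C10 and C11 hydroxyls | C=C([C@@H](O)C[C@H](O)C(C)(C)O)[C@H]1CC=C(C)[C@@H](O[Si](C)(C)C(C)(C)C)[C@H]1Oc2ccc(OC)cc2
F13 | step 19 | epoxy diester: C5 angelate of 25 | C=C([C@H](C[C@@H]1OC(C)(C)OC1(C)C)OC(=O)/C(C)=C\C)[C@H]2C[C@H]3O[C@@]3(C)[C@@H](OC(=O)/C(C)=C\C)[C@H]2Oc4ccc(OC)cc4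
F14 | step 23 | cyclic phenylboronate of 30 across the C4 and C6 oxygens | C=C([C@H](C[C@H](OS(C)(=O)=O)C(C)(C)O)OC(=O)/C(C)=C\C)[C@H]1C[C@H](Cl)[C@@]2(C)OB(c3ccccc3)O[C@@H]1[C@@H]2OC(=O)/C(C)=C\C
F15 | step 23 | cyclic phenylboronate of 31 across the C4 and C6 oxygens | C=C([C@H](C[C@H]1OC1(C)C)OC(=O)/C(C)=C\C)[C@H]1C[C@H](Cl)[C@@]2(C)OB(c3ccccc3)O[C@@H]1[C@@H]2OC(=O)/C(C)=C\C
A1 | alternative 1 | 7-chloro-1-methyl-2-oxabicyclo[2.2.2]oct-5-en-3-one (chlorine anti to the lactone oxygen) | O=C1[C@H]2C[C@H](Cl)[C@@](C)(O1)C=C2
A2 | alternative 1 | (1S)-4-methylcyclohexa-2,4-diene-1-carboxylic acid | OC(=O)[C@H]1CC=C(C)C=C1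
A3 | alternative 2 | 1-[cis-2-(tert-butyldimethylsilyloxy)-4-methylcyclohex-3-en-1-yl]-2-(4-methoxybenzyloxy)-5-methylhex-4-en-1-one | O=C([C@H](CC=C(C)C)OCc1ccc(OC)cc1)[C@H]2CCC(C)=C[C@H]2O[Si](C)(C)C(C)(C)C
A4 | alternative 2 | (E)-tert-butyldimethyl[(3-methylbuta-1,3-dien-1-yl)oxy]silane | C=C(C)/C=C/O[Si](C)(C)C(C)(C)C
A5 | alternative 2 | (4S)-4-(4-methoxybenzyloxy)-7-methylocta-1,6-dien-3-one | C=CC(=O)[C@H](CC=C(C)C)OCc1ccc(OC)cc1
A6 | alternative 3 | cis-fused 7-(tert-butyldimethylsilyloxy)-2-ethoxy-6-methyl-2,3,3a,4,7,7a-hexahydro-1-benzofuran | CCOC1C[C@H]2CC=C(C)[C@@H](O[Si](C)(C)C(C)(C)C)[C@H]2O1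
A7 | alternative 3 | bromoacetal: cis-6-(2-bromo-1-ethoxyethoxy)-5-(tert-butyldimethylsilyloxy)-4-methylcyclohexa-1,3-diene | C1=CC=C(C)[C@@H](O[Si](C)(C)C(C)(C)C)[C@H]1OC(CBr)OCC
A8 | alternative 3 | (1S,2R)-3-methylcyclohexa-3,5-diene-1,2-diol | C1=CC=C(C)[C@@H](O)[C@H]1O
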